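The tridepside is cut at its two aryl ester bonds. The central ring B is built as a non-aromatic cyclohexane-1,3-dione instead of being taken from an arene. A single base-mediated Michael–Claisen annulation of tert-butyl acetoacetate 1 and ethyl crotonate 2, two simple open-chain esters, forms C1–C6 and C3–C4. It also sets the C1 carboxyl, the C6 methyl and both oxygens of ring B. The feature exploited is the unequal oxygen pair of ring B: O4 carries the ring A acyl group, O2 is a free phenol. In the dione the open C4 enol oxygen is acylated, whereas C2 remains a ketone until dehydrogenation. Rings A and C derive from orsellinates.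

Key step: step 1

Assumption: orsellinic acid is taken as a catalogue compound; should supply fail, hydrogenolysis of the ring A acid (H2, Pd/C, EtOAc) would give it in one extra step.
Remark: the target has no stereocentre; the two centres of the saturated ring B intermediates are racemic and vanish on aromatisation.

Step 1
Reactants: 1 tert-butyl acetoacetate; 2 ethyl (E)-crotonate
Product: 4 tert-butyl trans-6-methyl-2,4-dioxocyclohexane-1-carboxylate (racemic), via Michael adduct 3 (not isolated)
Conditions: KOC(CH3)3 (1.05 equiv), (CH3)3COH, rt → 82 °C; then 1 M HCl, 0 °C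
Reagents that add atoms: none
Why: KOC(CH3)3 deprotonates 1 at its doubly activated C2, and this soft enolate adds in a Michael reaction to the beta-carbon of 2 to form ring B bond C1–C6 and adduct 3. Proton transfer then places the charge on the acetyl methyl of 3, which attacks the ethyl ester carbonyl and expels ethoxide in an intramolecular Claisen (Dieckmann-type) condensation that forms bond C3–C4. The closest known reaction type is the alkoxide-mediated condensation of acetoacetates with crotonates to dihydroorsellinates, here only moved to the tert-butyl ester. The single ring closes in the 6-(enolendo)-exo-trig mode, and the final deprotonation of the cyclic 1,3-dione to its stable enolate drains all the preceding equilibria. C6 arises as a racemate without any control element and C1 stays epimerisable and settles trans to the methyl group under thermodynamic control, which is irrelevant because both centres are erased in step 5. The step needs Michael addition before acylation and attack on the ethyl and not on the tert-butyl ester: the far higher acidity of C2 secures the first, and ring size secures the second, since the methyl enolate reaches the ethyl ester through a six-membered and the bulky tert-butyl ester only through a four-membered transition state.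

Step 2
Reactants: 5 methyl orsellinate
Product: 6 methyl 2,4-bis(benzyloxy)-6-methylbenzoate
Conditions: BnBr (2.4 equiv), K2CO3, DMF, 60 °C
Reagents that add atoms: benzyl bromide, BrCc1ccccc1
Why: Williamson ether synthesis in a dipolar aprotic solvent with warming, which should alkylate the free C4 phenol and also the chelated C2 phenol.

Step 3
Reactants: 6 methyl 2,4-bis(benzyloxy)-6-methylbenzoate
Product: 7 2,4-bis(benzyloxy)-6-methylbenzoic acid
Conditions: KOH, DMSO–H2O, 100 °C; then HCl, 0 °C
Reagents that add atoms: potassium hydroxide, [K+].[OH-]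
Why: Saponification (BAc2) of a doubly ortho-substituted benzoate needs poorly solvated hydroxide in hot aqueous DMSO, conditions under which aryl benzyl ethers are inert and the O-protected acid does not decarboxylate.

Step 4
Reactants: 7 2,4-bis(benzyloxy)-6-methylbenzoic acid; 4 tert-butyl trans-6-methyl-2,4-dioxocyclohexane-1-carboxylate
Product: 9 tert-butyl trans-4-{[2,4-bis(benzyloxy)-6-methylbenzoyl]oxy}-6-methyl-2-oxocyclohex-3-ene-1-carboxylate (racemic), via acid chloride 8 (not isolated)
Conditions: (COCl)2, cat. DMF, CH2Cl2, 0 °C → rt, evaporate; then 4 (1.0 equiv), Et3N, CH2Cl2, −10 → 0 °C, no DMAP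
Reagents that add atoms: oxalyl chloride, O=C(Cl)C(=O)Cl (supplies the chlorine of 8 only; no atom of it stays in 9)
Why: Acid chloride formation followed by base-mediated enol O-acylation of a cyclic 1,3-dione: the ammonium enolate meets the hard aroyl chloride at oxygen, O4 next to the C5 methylene is far more open than O2 flanked by C1 with its tert-butyl ester, and leaving out nucleophilic catalysts blocks the O-to-C acyl shift to C3.

Step 5
Reactants: 9 tert-butyl trans-4-{[2,4-bis(benzyloxy)-6-methylbenzoyl]oxy}-6-methyl-2-oxocyclohex-3-ene-1-carboxylate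
Product: 10 tert-butyl 4-{[2,4-bis(benzyloxy)-6-methylbenzoyl]oxy}-2-hydroxy-6-methylbenzoate
Conditions: DDQ (1.2 equiv), 1,4-dioxane, 80 °C
Reagents that add atoms: none
Why: Quinone dehydrogenation of a 2-oxocyclohex-3-ene-1-carboxylate to a salicylate: the beta-keto ester enolises to a cyclohexa-1,3-dienol, DDQ abstracts the tertiary C6 hydride to give a cation stabilised by the C2 hydroxyl, the C4 acyloxy and the C6 methyl groups, loss of a C5 proton gives the arene, and the dry neutral medium should spare the enol ester, the tert-butyl ester and the aryl benzyl ethers.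

Step 6
Reactants: 10 tert-butyl 4-{[2,4-bis(benzyloxy)-6-methylbenzoyl]oxy}-2-hydroxy-6-methylbenzoate
Product: 11 tert-butyl 2-(benzyloxy)-4-{[2,4-bis(benzyloxy)-6-methylbenzoyl]oxy}-6-methylbenzoate
Conditions: BnBr, K2CO3, DMF, rt → 40 °C
Reagents that add atoms: benzyl bromide, BrCc1ccccc1
Why: Williamson ether synthesis at the only acidic site left (ring B O2), while the doubly ortho-substituted A–B aryl ester is too hindered to be opened by carbonate or phenoxide at this temperature.

Step 7
Reactants: 11 tert-butyl 2-(benzyloxy)-4-{[2,4-bis(benzyloxy)-6-methylbenzoyl]oxy}-6-methylbenzoate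
Product: 12 2-(benzyloxy)-4-{[2,4-bis(benzyloxy)-6-methylbenzoyl]oxy}-6-methylbenzoic acid
Conditions: CF3CO2H–CH2Cl2 (1:4 v/v), 0 °C → rt
Reagents that add atoms: none
Why: Acidolysis of the tert-butyl ester by alkyl–oxygen fission (AAL1, loss of the tert-butyl cation as isobutene) leaves benzyl ethers and the aryl ester alone, which is why this ester was chosen in 1.

Step 8
Reactants: 13 orsellinic acid
Product: 14 benzyl orsellinate
Conditions: BnBr (1.05 equiv), KHCO3, DMF, rt → 40 °C
Reagents that add atoms: benzyl bromide, BrCc1ccccc1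
Why: Chemoselective SN2 alkylation of the carboxylate: KHCO3 ionises only the carboxylic acid, so both phenols stay free, and the mild temperature avoids decarboxylation of the electron-rich acid.

Step 9
Reactants: 12 2-(benzyloxy)-4-{[2,4-bis(benzyloxy)-6-methylbenzoyl]oxy}-6-methylbenzoic acid; 14 benzyl orsellinate
Product: 16 benzyl 4-{[2-(benzyloxy)-4-{[2,4-bis(benzyloxy)-6-methylbenzoyl]oxy}-6-methylbenzoyl]oxy}-2-hydroxy-6-methylbenzoate, via mixed anhydride 15 (not isolated)
Conditions: 12, (CF3CO)2O, toluene, 0 °C; then 14, rt; aq. NaHCO3 work-up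
Reagents that add atoms: trifluoroacetic anhydride, O=C(OC(=O)C(F)(F)F)C(F)(F)F (supplies the trifluoroacetyl group of 15 only; no atom of it stays in 16)
Why: Mixed-anhydride esterification with trifluoroacetic anhydride, the established way to join hindered electron-rich benzoic acids to phenols in depside synthesis: 15 passes on its aroyl group by an acylium-like pathway to the open C4 hydroxyl of 14, whereas the C2 hydroxyl is tied up in a hydrogen bond to the benzyl ester and flanked by it.

Step 10
Reactants: 16 benzyl 4-{[2-(benzyloxy)-4-{[2,4-bis(benzyloxy)-6-methylbenzoyl]oxy}-6-methylbenzoyl]oxy}-2-hydroxy-6-methylbenzoate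
Product: 17 benzyl 4-{[2-(benzyloxy)-4-{[2,4-bis(benzyloxy)-6-methylbenzoyl]oxy}-6-methylbenzoyl]oxy}-2-methoxy-6-methylbenzoate
Conditions: MeI, K2CO3, DMF, rt
Reagents that add atoms: iodomethane, CI
Why: Williamson methylation of the single free phenol (ring C O2), every other oxygen being benzylated or acylated, under dry conditions in which the hindered depside esters should persist.

Step 11
Reactants: 17 benzyl 4-{[2-(benzyloxy)-4-{[2,4-bis(benzyloxy)-6-methylbenzoyl]oxy}-6-methylbenzoyl]oxy}-2-methoxy-6-methylbenzoate
Product: 18 4-{[4-{[2,4-dihydroxy-6-methylbenzoyl]oxy}-2-hydroxy-6-methylbenzoyl]oxy}-2-methoxy-6-methylbenzoic acid (CNP0283563.0)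
Conditions: H2 (1 atm), Pd/C (10 wt% Pd), EtOAc, rt
Reagents that add atoms: none
Why: Catalytic hydrogenolysis removes the three benzyl ethers and the benzyl ester in one neutral operation in a non-nucleophilic solvent, so both depside esters and the methyl ether stay intact.

Compound list
1 | tert-butyl acetoacetate | CC(=O)CC(=O)OC(C)(C)C | starting material
2 | ethyl (E)-crotonate | C/C=C/C(=O)OCC | starting material
3 | 1-tert-butyl 5-ethyl 2-acetyl-3-methylpentanedioate (Michael adduct, racemic mixture of diastereomers, not isolated) | CCOC(=O)CC(C)C(C(C)=O)C(=O)OC(C)(C)C | intermediate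
4 | tert-butyl trans-6-methyl-2,4-dioxocyclohexane-1-carboxylate (racemic, (1S,6R) drawn, diketo form drawn, largely enolised) | C[C@@H]1CC(=O)CC(=O)[C@H]1C(=O)OC(C)(C)C | intermediate
5 | methyl orsellinate (methyl 2,4-dihydroxy-6-methylbenzoate) | COC(=O)c1c(C)cc(O)cc1O | starting material
6 | methyl 2,4-bis(benzyloxy)-6-methylbenzoate | COC(=O)c1c(C)cc(OCc2ccccc2)cc1OCc1ccccc1 | intermediate
7 | 2,4-bis(benzyloxy)-6-methylbenzoic acid | OC(=O)c1c(C)cc(OCc2ccccc2)cc1OCc1ccccc1 | intermediate
8 | 2,4-bis(benzyloxy)-6-methylbenzoyl chloride (not isolated) | ClC(=O)c1c(C)cc(OCc2ccccc2)cc1OCc1ccccc1 | intermediate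
9 | tert-butyl trans-4-{[2,4-bis(benzyloxy)-6-methylbenzoyl]oxy}-6-methyl-2-oxocyclohex-3-ene-1-carboxylate (racemic, (1S,6R) drawn) | C[C@@H]1CC(OC(=O)c2c(C)cc(OCc3ccccc3)cc2OCc2ccccc2)=CC(=O)[C@H]1C(=O)OC(C)(C)C | intermediate
10 | tert-butyl 4-{[2,4-bis(benzyloxy)-6-methylbenzoyl]oxy}-2-hydroxy-6-methylbenzoate | CC(C)(C)OC(=O)c1c(C)cc(OC(=O)c2c(C)cc(OCc3ccccc3)cc2OCc2ccccc2)cc1O | intermediate
11 | tert-butyl 2-(benzyloxy)-4-{[2,4-bis(benzyloxy)-6-methylbenzoyl]oxy}-6-methylbenzoate | CC(C)(C)OC(=O)c1c(C)cc(OC(=O)c2c(C)cc(OCc3ccccc3)cc2OCc2ccccc2)cc1OCc1ccccc1 | intermediate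
12 | 2-(benzyloxy)-4-{[2,4-bis(benzyloxy)-6-methylbenzoyl]oxy}-6-methylbenzoic acid | OC(=O)c1c(C)cc(OC(=O)c2c(C)cc(OCc3ccccc3)cc2OCc2ccccc2)cc1OCc1ccccc1 | intermediate
13 | orsellinic acid (2,4-dihydroxy-6-methylbenzoic acid) | OC(=O)c1c(C)cc(O)cc1O | starting material
14 | benzyl orsellinate (benzyl 2,4-dihydroxy-6-methylbenzoate) | O=C(OCc1ccccc1)c1c(C)cc(O)cc1O | intermediate
15 | 2-(benzyloxy)-4-{[2,4-bis(benzyloxy)-6-methylbenzoyl]oxy}-6-methylbenzoic trifluoroacetic anhydride (not isolated) | FC(F)(F)C(=O)OC(=O)c1c(C)cc(OC(=O)c2c(C)cc(OCc3ccccc3)cc2OCc2ccccc2)cc1OCc1ccccc1 | intermediate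
16 | benzyl 4-{[2-(benzyloxy)-4-{[2,4-bis(benzyloxy)-6-methylbenzoyl]oxy}-6-methylbenzoyl]oxy}-2-hydroxy-6-methylbenzoate | O=C(OCc1ccccc1)c1c(C)cc(OC(=O)c2c(C)cc(OC(=O)c3c(C)cc(OCc4ccccc4)cc3OCc3ccccc3)cc2OCc2ccccc2)cc1O | intermediate
17 | benzyl 4-{[2-(benzyloxy)-4-{[2,4-bis(benzyloxy)-6-methylbenzoyl]oxy}-6-methylbenzoyl]oxy}-2-methoxy-6-methylbenzoate | O=C(OCc1ccccc1)c1c(C)cc(OC(=O)c2c(C)cc(OC(=O)c3c(C)cc(OCc4ccccc4)cc3OCc3ccccc3)cc2OCc2ccccc2)cc1OC | intermediate
18 | 4-{[4-{[2,4-dihydroxy-6-methylbenzoyl]oxy}-2-hydroxy-6-methylbenzoyl]oxy}-2-methoxy-6-methylbenzoic acid (CNP0283563.0, achiral) | COc1cc(OC(=O)c2c(C)cc(OC(=O)c3c(C)cc(O)cc3O)cc2O)cc(C)c1C(=O)O | target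

Total step count: 11.
Longest linear sequence: 9 steps (5 → 6 → 7 → 9 → 10 → 11 → 12 → 16 → 17 → 18, that is steps 2, 3, 4, 5, 6, 7, 9, 10 and 11).

Steps most likely to fail

Step 5 (aromatisation).
- What may go wrong: enolisation may be slow. The dienol may bond to the quinone instead of giving up hydride. The enol ester may be lost on prolonged heating.
- The fallback sets out from 9 and comes back at 10. It replaces hydride abstraction by functionalisation and elimination at C1.
- 9 is treated with PhSeCl and pyridine in CH2Cl2 at 0 °C. This should selenenylate the beta-keto ester carbon on the face away from the C6 methyl and give the C1 phenylselenide F1.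
- H2O2 (or mCPBA at low temperature) oxidises it to the selenoxide F2. Its selenium is cis to H6, so syn elimination followed by spontaneous enolisation should give 10 at or below room temperature.

Step 4 (enol O-acylation).
- What may go wrong: acylation may spread over O4, O2 and C3. The acyl group may migrate from oxygen to carbon. The enol ester may hydrolyse during isolation.
- The fallback sets out from 4 and comes back at 10. It aromatises first and leaves the differentiation of the two oxygens to hydrogen bonding.
- 4 is silylated on both enol oxygens (Me3SiCl, Et3N, THF), which needs no site selectivity, to give the bis(trimethylsilyl) dienol ether F3.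
- DDQ at room temperature dehydrogenates this cyclohexa-1,3-diene to tert-butyl 6-methyl-2,4-bis(trimethylsilyloxy)benzoate F4.
- Dilute aqueous citric acid in THF removes the silyl groups and gives tert-butyl orsellinate F5.
- Acid chloride 8 with Et3N in CH2Cl2 at 0 °C then acylates the non-chelated C4 hydroxyl to give 10.

Step 10 (late methylation).
- What may go wrong: alkylation of the chelated and flanked phenol may be slow. During that time carbonate or phenoxide could open or scramble the two depside esters.
- The fallback sets out from 14 and comes back at 17. It installs the methyl ether before the coupling.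
- 14 is silylated at its open C4 hydroxyl (iPr3SiCl, imidazole, DMF) to benzyl 2-hydroxy-6-methyl-4-(triisopropylsilyloxy)benzoate F6.
- MeI and K2CO3 in acetone give benzyl 2-methoxy-6-methyl-4-(triisopropylsilyloxy)benzoate F7.
- Bu4NF buffered with AcOH in THF frees benzyl 4-hydroxy-2-methoxy-6-methylbenzoate F8.
- This monophenol is joined to 12 under the conditions of step 9 (through 15) to give 17 directly, without 16.

Further compounds
F1 | step 5 | tert-butyl 4-{[2,4-bis(benzyloxy)-6-methylbenzoyl]oxy}-6-methyl-2-oxo-1-(phenylselanyl)cyclohex-3-ene-1-carboxylate (racemic, selenium trans to the C6 methyl) | C[C@@H]1CC(OC(=O)c2c(C)cc(OCc3ccccc3)cc2OCc2ccccc2)=CC(=O)[C@]1([Se]c1ccccc1)C(=O)OC(C)(C)C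
F2 | step 5 | tert-butyl 4-{[2,4-bis(benzyloxy)-6-methylbenzoyl]oxy}-6-methyl-2-oxo-1-(phenylseleninyl)cyclohex-3-ene-1-carboxylate (racemic, configuration at selenium undefined) | C[C@@H]1CC(OC(=O)c2c(C)cc(OCc3ccccc3)cc2OCc2ccccc2)=CC(=O)[C@]1([Se](=O)c1ccccc1)C(=O)OC(C)(C)C
F3 | step 4 | tert-butyl 6-methyl-2,4-bis(trimethylsilyloxy)cyclohexa-1,3-diene-1-carboxylate (racemic) | C[C@@H]1CC(O[Si](C)(C)C)=CC(O[Si](C)(C)C)=C1C(=O)OC(C)(C)C
F4 | step 4 | tert-butyl 6-methyl-2,4-bis(trimethylsilyloxy)benzoate | CC(C)(C)OC(=O)c1c(C)cc(O[Si](C)(C)C)cc1O[Si](C)(C)C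
F5 | step 4 | tert-butyl orsellinate (tert-butyl 2,4-dihydroxy-6-methylbenzoate) | CC(C)(C)OC(=O)c1c(C)cc(O)cc1O
F6 | step 10 | benzyl 2-hydroxy-6-methyl-4-(triisopropylsilyloxy)benzoate | O=C(OCc1ccccc1)c1c(C)cc(O[Si](C(C)C)(C(C)C)C(C)C)cc1O
F7 | step 10 | benzyl 2-methoxy-6-methyl-4-(triisopropylsilyloxy)benzoate | O=C(OCc1ccccc1)c1c(C)cc(O[Si](C(C)C)(C(C)C)C(C)C)cc1OC
F8 | step 10 | benzyl 4-hydroxy-2-methoxy-6-methylbenzoate | O=C(OCc1ccccc1)c1c(C)cc(O)cc1OC
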